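**Plan** (ring numbering: O1, O2, C3 bearing H and CH2CO2Me, C4=C5, C6 bearing OMe and the C18 tail)
- Retrosynthetic cuts, in order: the C6 ketal configuration (equilibration in acidic MeOH); O2–C3 (peroxy-Michael); O1–C6 and C6–OMe (perketalisation of a ketone); both σ-bonds beside the ring alkene, C3–C4 and C5–C6, in one cut; and last the tail alkene C14'=C15' (Julia–Kocienski).
- Enabling feature: C4=C5 is an unsubstituted cis-CH=CH. It lies between C6 (ketone level, an acyl carbon) and C3 (the β-carbon of the acetate arm, that is the β-carbon of an acrylate). The dioxine ring is therefore two electrophilic carbons bridged twice, once by a cis-vinylene dianion (a distannane made from acetylene) and once by O1–O2 (H2O2).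
- Forward order: the tail acid chloride is made from ω-pentadecalactone and crotonaldehyde. A three-component vinylene stitching with methyl (E)-3-iodoacrylate then gives the full chain as a (2E,4Z)-6-oxodienoate. H2O2/MeOH is added at C6, and a 6-exo-trig closure forms the only ring.
- Stereochemistry: the tail E,E geometry comes from crotonaldehyde and the Julia–Kocienski step. The ring Z geometry comes from syn-distannation and stereoretentive couplings. C3 (R) comes from a chiral amine–squaramide catalyst in the ring closure. C6 (R) comes from anomeric (thermodynamic) control, with OMe pseudoaxial and cis to the acetate arm.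

Key step: step 8

Assumption: methyl (E)-3-iodoacrylate is taken as a catalogue chemical, and the squaramide for step 10 is whichever pseudoenantiomer gives the (3R) product.

**Step 1**
Reactants: 1 ω-pentadecalactone (oxacyclohexadecan-2-one)
Product: 2 methyl 15-hydroxypentadecanoate
Conditions: MeOH, H2SO4 (cat.), reflux
Reagents that add atoms: methanol, CO
Why: Acid-catalysed transesterification in a large excess of methanol should open the macrolactone to the hydroxy ester, which holds the thirteen methylene groups of the tail between its two functional carbons.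

**Step 2**
Reactants: 2 methyl 15-hydroxypentadecanoate
Product: 3 methyl 15-[(1-phenyl-1H-tetrazol-5-yl)sulfanyl]pentadecanoate
Conditions: 1-phenyl-1H-tetrazole-5-thiol, PPh3, DIAD, THF, 0 °C → rt
Reagents that add atoms: 1-phenyl-1H-tetrazole-5-thiol, Sc1nnnn1-c1ccccc1
Why: The Mitsunobu reaction of an unhindered primary alcohol with the acidic heteroaryl thiol is the standard entry to Julia–Kocienski sulfones and leaves the ester untouched.

**Step 3**
Reactants: 3 methyl 15-[(1-phenyl-1H-tetrazol-5-yl)sulfanyl]pentadecanoate
Product: 4 methyl 15-[(1-phenyl-1H-tetrazol-5-yl)sulfonyl]pentadecanoate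
Conditions: (NH4)6Mo7O24·4H2O (cat.), 30 % aq. H2O2, EtOH, 0 °C → rt
Reagents that add atoms: hydrogen peroxide, OO
Why: Molybdate-catalysed sulfide-to-sulfone oxidation is placed before any alkene is present, so sulfur is the only oxidisable site.

**Step 4**
Reactants: 4 methyl 15-[(1-phenyl-1H-tetrazol-5-yl)sulfonyl]pentadecanoate; 5 (E)-crotonaldehyde
Product: 6 methyl (15E,17E)-nonadeca-15,17-dienoate
Conditions: KN(SiMe3)2, DME, −60 °C; then 5, −60 °C → rt
Reagents that add atoms: none
Why: In the Julia–Kocienski olefination the sulfone α-carbon (more acidic than the ester α-carbon) adds to the enal, and Smiles rearrangement with anti-elimination should favour the new E alkene with potassium in DME, while the E alkene of 5 is carried over.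

**Step 5**
Reactants: 6 methyl (15E,17E)-nonadeca-15,17-dienoate
Product: 7 (15E,17E)-nonadeca-15,17-dienoic acid
Conditions: LiOH, THF/MeOH/H2O, rt; then dilute HCl
Reagents that add atoms: lithium hydroxide, [Li+].[OH-]
Why: Saponification of an unhindered methyl ester does not affect the remote unactivated diene.

**Step 6**
Reactants: 7 (15E,17E)-nonadeca-15,17-dienoic acid
Product: 8 (15E,17E)-nonadeca-15,17-dienoyl chloride
Conditions: 1-chloro-N,N,2-trimethylprop-1-en-1-amine, CH2Cl2, 0 °C → rt; used crude
Reagents that add atoms: 1-chloro-N,N,2-trimethylprop-1-en-1-amine, CC(C)=C(Cl)N(C)C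
Why: Acid chloride formation with an α-chloroenamine runs under neutral conditions without free HCl, so the tail diene should not be hydrochlorinated or isomerised.

**Step 7**
Reactants: 9 acetylene; 10 hexamethylditin
Product: 11 (Z)-1,2-bis(trimethylstannyl)ethene
Conditions: Pd(PPh3)4 (cat.), 1,4-dioxane, acetylene (1 atm), 60 °C, dark; distillation
Reagents that add atoms: none
Why: In the distannation catalysed by zerovalent palladium, oxidative addition of Sn–Sn, syn insertion of acetylene and reductive elimination place both tin atoms on the same side, which fixes the Z geometry of the future ring alkene.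

**Step 8**
Reactants: 8 (15E,17E)-nonadeca-15,17-dienoyl chloride; 11 (Z)-1,2-bis(trimethylstannyl)ethene; 12 methyl (E)-3-iodoacrylate
Product: 14 methyl (2E,4Z,20E,22E)-6-oxotetracosa-2,4,20,22-tetraenoate, via Z-stannyl enone 13 (not isolated)
Conditions: Pd2(dba)3 (cat.), P(2-furyl)3, THF, rt, 8 added slowly to 11 (slight excess); then 12, Cu(O2C-C4H3S) (copper thiophene-2-carboxylate, stoichiometric), DMF, 0 °C → rt, dark
Reagents that add atoms: none
Why: Zerovalent palladium inserts into the C–Cl bond of 8, one C–Sn bond of 11 transmetalates with retention and reductive elimination makes the acyl–vinyl bond (future C5–C6) to give 13; after addition of 12 and the copper carboxylate the second C–Sn bond is handed from tin to copper to the alkenylpalladium iodide formed from 12, and reductive elimination makes the vinyl–vinyl bond (future C3–C4), so both σ-bonds beside the ring alkene arise in one flask from one two-carbon linchpin. The closest known reaction type is the double Stille stitching of two electrophilic termini with a 1,2-distannylethene, composed here of an acyl Stille ketone synthesis and a copper-carboxylate-assisted Stille coupling of an alkenyl iodide. No ring is closed and no stereocentre is formed; the stereochemical content is the alkene geometry, 4Z carried over from 11 and 2E from 12, because every elementary step at sp2 carbon is stereoretentive. The selectivity needed is hetero- over homo-double coupling, and it is secured by the order of addition and by the substrate: once acylated, the remaining stannane in 13 is electron-poor and internally O→Sn coordinated, so it should resist a second acylpalladium species under copper-free conditions and react only once the copper carboxylate is added. The medium is neutral and base-free, so 8 cannot form a ketene, the tail diene (no C–halogen or C–metal bond) is a spectator, and the Z-enone is not exposed to acid or nucleophiles. The product holds every carbon of the target except the ketal methyl and presents C6 and C3 as two electrophilic sites, held cis, which H2O2 has to bridge.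

**Step 9**
Reactants: 14 methyl (2E,4Z,20E,22E)-6-oxotetracosa-2,4,20,22-tetraenoate
Product: 15 methyl (2E,4Z,20E,22E)-6-hydroperoxy-6-methoxytetracosa-2,4,20,22-tetraenoate (racemic at C6)
Conditions: urea·H2O2 (excess), Sc(OTf)3 (cat.), MeOH/CH2Cl2, 0 °C → rt
Reagents that add atoms: urea–hydrogen peroxide (delivers H2O2), NC(N)=O.OO; methanol, CO
Why: In this Lewis-acid-catalysed perketalisation of a ketone (α-methoxy hydroperoxide formation) the electron-poor dienoate should raise the carbonyl electrophilicity and disfavour charge delocalisation into C4=C5, so the Z geometry should persist; C6 forms without control and is corrected in step 11.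

**Step 10**
Reactants: 15 methyl (2E,4Z,20E,22E)-6-hydroperoxy-6-methoxytetracosa-2,4,20,22-tetraenoate
Product: 16 methyl 2-[(3R)-6-methoxy-6-[(14E,16E)-octadeca-14,16-dien-1-yl]-3,6-dihydro-1,2-dioxin-3-yl]acetate (both C6 epimers)
Conditions: quinine- or quinidine-derived N-[3,5-bis(trifluoromethyl)phenyl]squaramide (10 mol %, pseudoenantiomer giving the drawn C3 configuration), toluene, −20 °C; AcOH quench
Reagents that add atoms: none
Why: Proposed new method: the quinuclidine nitrogen (basicity close to that of the secondary amines known to trigger this closure) takes up the OOH proton while the squaramide N–H pair binds the ester carbonyl of the E-enoate, so the peroxy oxygen should attack C3 in a 6-exo-trig conjugate addition from the face left open in the chiral pocket and set C3 (R) under catalyst control for both C6 epimers of 15; the closest known reaction types are the amine-promoted, non-asymmetric cyclisation of α-alkoxy hydroperoxides onto enoates to give 1,2-dioxane-3-acetates and the bifunctional-organocatalyst intramolecular oxa-Michael addition of alcohols to α,β-unsaturated esters.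

**Step 11**
Reactants: 16 methyl 2-[(3R)-6-methoxy-6-[(14E,16E)-octadeca-14,16-dien-1-yl]-3,6-dihydro-1,2-dioxin-3-yl]acetate (both C6 epimers)
Product: 17 xestin A, methyl 2-[(3R,6R)-6-methoxy-6-[(14E,16E)-octadeca-14,16-dien-1-yl]-3,6-dihydro-1,2-dioxin-3-yl]acetate
Conditions: camphorsulfonic acid (cat.), MeOH/CH2Cl2, rt; chromatography, C6 epimer resubmitted
Reagents that add atoms: methanol, CO
Why: Acid-catalysed ketal exchange ionises only C6–OMe, so C3 is untouched, and should funnel both epimers towards the isomer with OMe pseudoaxial (anomeric effect) and both carbon chains pseudoequatorial, which is the 3,6-cis (3R,6R) compound.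

**Compound list**
1 | ω-pentadecalactone (oxacyclohexadecan-2-one) | O=C1CCCCCCCCCCCCCCO1 | starting material
2 | methyl 15-hydroxypentadecanoate | COC(=O)CCCCCCCCCCCCCCO | intermediate
3 | methyl 15-[(1-phenyl-1H-tetrazol-5-yl)sulfanyl]pentadecanoate | COC(=O)CCCCCCCCCCCCCCSc1nnnn1-c1ccccc1 | intermediate
4 | methyl 15-[(1-phenyl-1H-tetrazol-5-yl)sulfonyl]pentadecanoate | COC(=O)CCCCCCCCCCCCCCS(=O)(=O)c1nnnn1-c1ccccc1 | intermediate
5 | (E)-crotonaldehyde | C/C=C/C=O | starting material
6 | methyl (15E,17E)-nonadeca-15,17-dienoate | C/C=C/C=C/CCCCCCCCCCCCCC(=O)OC | intermediate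
7 | (15E,17E)-nonadeca-15,17-dienoic acid | C/C=C/C=C/CCCCCCCCCCCCCC(=O)O | intermediate
8 | (15E,17E)-nonadeca-15,17-dienoyl chloride | C/C=C/C=C/CCCCCCCCCCCCCC(=O)Cl | intermediate
9 | acetylene | C#C | starting material
10 | hexamethylditin | C[Sn](C)(C)[Sn](C)(C)C | starting material
11 | (Z)-1,2-bis(trimethylstannyl)ethene | C[Sn](C)(C)/C=C\[Sn](C)(C)C | intermediate
12 | methyl (E)-3-iodoacrylate | COC(=O)/C=C/I | starting material
13 | (1Z,17E,19E)-1-(trimethylstannyl)henicosa-1,17,19-trien-3-one (not isolated) | C/C=C/C=C/CCCCCCCCCCCCCC(=O)/C=C\[Sn](C)(C)C | intermediate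
14 | methyl (2E,4Z,20E,22E)-6-oxotetracosa-2,4,20,22-tetraenoate | C/C=C/C=C/CCCCCCCCCCCCCC(=O)/C=C\C=C\C(=O)OC | intermediate
15 | methyl (2E,4Z,20E,22E)-6-hydroperoxy-6-methoxytetracosa-2,4,20,22-tetraenoate (racemic) | C/C=C/C=C/CCCCCCCCCCCCCC(OC)(OO)/C=C\C=C\C(=O)OC | intermediate
16 | methyl 2-[(3R)-6-methoxy-6-[(14E,16E)-octadeca-14,16-dien-1-yl]-3,6-dihydro-1,2-dioxin-3-yl]acetate (both C6 epimers) | C/C=C/C=C/CCCCCCCCCCCCCC1(OC)C=C[C@@H](CC(=O)OC)OO1 | intermediate
17 | xestin A, (3R,6R) | C/C=C/C=C/CCCCCCCCCCCCC[C@]1(OC)C=C[C@@H](CC(=O)OC)OO1 | target

**Total step count:** 11. **Longest linear sequence:** 10 (steps 1–6 and 8–11, from ω-pentadecalactone).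

**Steps most likely to fail**

**Step 10.**
- Facial discrimination may be poor because an ester binds the catalyst only weakly.
- One C6 epimer may be mismatched with the catalyst and stall.
- The amine may induce Kornblum–DeLaMare fragmentation, or retro-Michael/Michael erosion of the C3 configuration.

Fallback (known chemistry), setting out from 15: the closure is run with an achiral secondary amine (Et2NH in CF3CH2OH) to give the stereorandom dioxine F1. Equilibration in acidic methanol as in step 11 then gives the racemic cis-peroxyketal, that is 17 together with its enantiomer ent-xestin A F2. A hydrolase of the lipase class (for example Candida antarctica lipase B, phosphate buffer/MTBE) is selected from a screen so that the unwanted antipode reacts faster. It hydrolyses F2 to the (3S,6S)-carboxylic acid F3, which is removed by a mild basic wash. The unreacted ester rejoins the route at 17.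

**Step 9.**
- The 4Z alkene may drift to 4E.
- Methanol or H2O2 may add in conjugate fashion to the enone.
- The ketalisation equilibrium may be unfavourable.
- Acid may induce vinyl migration with O–O cleavage.

Fallback, setting out from 14: the ketone is first ketalised under aprotic kinetic conditions (Me3SiOMe, cat. Me3SiOTf, CH2Cl2, −78 °C) to the dimethyl ketal F4. A single methoxy group is then exchanged for OOH with anhydrous ethereal H2O2 and catalytic camphorsulfonic acid at low temperature. This rejoins the route at 15.

**Step 8.**
- Double coupling may turn statistical.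
- The intermediate may protodestannylate.
- The enone may isomerise Z to E through palladium hydride or phosphine addition.
- The Z-dienone may undergo oxa-6π closure.

Fallback, setting out from 12 and 8: the geometry is set by syn-hydrogenation instead of by a stereoretentive coupling.
- Sonogashira coupling of 12 with trimethylsilylacetylene (PdCl2(PPh3)2, CuI, Et3N) gives methyl (E)-5-(trimethylsilyl)pent-2-en-4-ynoate F5.
- K2CO3/MeOH gives methyl (E)-pent-2-en-4-ynoate F6.
- Acyl Sonogashira coupling of F6 with 8 (PdCl2(PPh3)2, CuI, one equivalent of Et3N, THF) gives the enynone methyl (2E,20E,22E)-6-oxotetracosa-2,20,22-trien-4-ynoate F7.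
- Semihydrogenation (H2, Pd/CaCO3 poisoned with Pb(OAc)2, quinoline, EtOAc) rejoins the route at 14.

**Further compounds**
F1 | step 10 | methyl 2-[6-methoxy-6-[(14E,16E)-octadeca-14,16-dien-1-yl]-3,6-dihydro-1,2-dioxin-3-yl]acetate, all ring stereoisomers | C/C=C/C=C/CCCCCCCCCCCCCC1(OC)C=CC(CC(=O)OC)OO1
F2 | step 10 | ent-xestin A, (3S,6S) | C/C=C/C=C/CCCCCCCCCCCCC[C@@]1(OC)C=C[C@H](CC(=O)OC)OO1
F3 | step 10 | 2-[(3S,6S)-6-methoxy-6-[(14E,16E)-octadeca-14,16-dien-1-yl]-3,6-dihydro-1,2-dioxin-3-yl]acetic acid | C/C=C/C=C/CCCCCCCCCCCCC[C@@]1(OC)C=C[C@H](CC(=O)O)OO1
F4 | step 9 | methyl (2E,4Z,20E,22E)-6,6-dimethoxytetracosa-2,4,20,22-tetraenoate | C/C=C/C=C/CCCCCCCCCCCCCC(OC)(OC)/C=C\C=C\C(=O)OC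
F5 | step 8 | methyl (E)-5-(trimethylsilyl)pent-2-en-4-ynoate | COC(=O)/C=C/C#C[Si](C)(C)C
F6 | step 8 | methyl (E)-pent-2-en-4-ynoate | COC(=O)/C=C/C#C
F7 | step 8 | methyl (2E,20E,22E)-6-oxotetracosa-2,20,22-trien-4-ynoate | C/C=C/C=C/CCCCCCCCCCCCCC(=O)C#C/C=C/C(=O)OC
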